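| setting | teal | blue | flask |
|---|---|---|---|
| starting material | 0.40 M | 0.40 M | 0.40 M |
| partner | 0.95 equiv | 0.95 equiv | 0.950 equiv |
| temperature | 5 °C | 0 °C | 5 °C |
| remark | the very flask that is asked about, followed so far | run made earlier |  |
| time |  |  | 12 min |

- teal (time / min: target / %, starting material / %): 2.50: 27.6, 42.5; 5.00: 33.0, 27.7; 8.00: 38.0, 20.5; 10.0: 37.4, 17.5
- blue (time / min: target / %, starting material / %): 2.50: 22.1, 54.9; 5.00: 29.0, 39.6; 8.00: 32.9, 30.2; 10.0: 34.9, 24.2

(standard deviation of a reading: 1 percentage point)

- target, in percent of the starting material first charged, at 12 min
- what to do for the largest gain in target; "none" if nothing gains more than 2 percentage points (north / east / south-east / north-east / none)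
- target present, with what was taken out counted in, in percent of the starting material first charged, after east
- target present, with what was taken out counted in, in percent of the starting material first charged, after north-east

- north: at 12 min add partner, 100% of the amount charged, then wait 6.0 min
- east: at 12 min raise the temperature by 15 K, then wait 6.0 min
- south-east: change nothing and wait 6.0 min more
- north-east: at 12 min take out 90% of the target then present, then wait 6.0 min

- what is taken out of target is counted as made
- additions bring no volume worth counting

Start from one ratio: c(partner)/c(starting material) is charged at 0.950 in the teal run, which is the asked flask followed so far. At the bench one calls that equal charges and draws the reciprocal of c(starting material) as a straight line against time. Do it honestly: in units of the charge the mean slope is 0.541 min⁻¹ up to 2.50 min but 0.471 min⁻¹ up to 10.0 min, so the line sags.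

Now find the border. Assume each starting material lost takes one partner. Then the ratio has fallen to 0.714 at the last reading, and equal charges no longer describe the teal flask. Partner is the limiting reagent, and a straight line cannot show where it stops. Use that line for 2.00 min more and no further: it leaves 15.0% of the starting material at 12 min.

Then reckon with partner. The last teal reading has lost 82.5% of the starting material and holds 37.4% target. That gives 0.453, with the scatter of a reading. Call it s, the selectivity: target made per starting material lost. The blue run reads 0.460.

My reckoning for the flask at 12 min is 38.5% target. The partner charge allows s times 0.950, or 43.1%, so 4.5 percentage points remains. Added partner opens s times the starting material left, 6.8 points, which is more, so I choose north.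

The forecast says 38.4% (37.2% to 39.6%) and north. After east it gives 38.5% (35% to 42.5%), after north-east 40% (38.8% to 41.3%). Its ground: “Waiting gives almost nothing, because partner is starving.”

The flask gives 38.7%, and north gains 6.6 points, against 3.6 points for east and 1.7 points for waiting. East ends at 42.2%, north-east at 40.4%.

    starting material + partner → target (k = 0.665 L mol⁻¹ min⁻¹, Ea = 64.0 kJ mol⁻¹)
    starting material + partner → isomer of the product (k = 0.795 L mol⁻¹ min⁻¹, Ea = 62.0 kJ mol⁻¹)
    (constants at 5 °C)

At 12.0 min the flask holds 15.1% of its starting material and 10.6% of its partner. s times that starting material is 6.8 points, the reckoned opening for north, which gained 6.6 points in 6.0 min.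

Take the neighbour charged with 0.240 equiv of partner: s times that charge gives 10.9% target. Computed, that neighbour holds 10.9% target at 12.0 min, with 0.370% of its partner and 76.1% of its starting material left.

The numbers in the tables come from a simulation for substances that don't exist.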